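The reading comes at 8.0 h in the flasks winter, midnight and noon, and the intermediate then standing is what the substrate has fed in, less what has drained away.

| flask | substrate | temperature | remark | time |
|---|---|---|---|---|
| Thursday's | 0.035 M | 12 °C | run made earlier |  |
| Monday's | 0.14 M | 29 °C | run made earlier |  |
| winter | 0.071 M | 5 °C |  | 8.0 h |
| midnight | 0.071 M | 35 °C |  | 8.0 h |
| noon | 0.071 M | 20 °C |  | 8.0 h |

Thursday's run (percent of the substrate charged)

| time / h | intermediate / % | target / % | substrate / % |
|---|---|---|---|
| 0.417 | 1.6 | 0 | 101.1 |
| 0.667 | 0 | 1.3 | 99.8 |
| 1.33 | 2.6 | 1.4 | 97.0 |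
| 2.50 | 4.1 | 0 | 94.1 |
| 5.00 | 6.0 | 0.6 | 88.2 |

Monday's run (percent of the substrate charged)

| time / min | intermediate / % | target / % | substrate / % |
|---|---|---|---|
| 20.0 | 7.4 | 0 | 91.8 |
| 40.0 | 10.1 | 1.8 | 86.4 |
| 60.0 | 12.9 | 1.2 | 78.5 |
| 80.0 | 14.8 | 0 | 72.5 |
| 90.0 | 17.3 | 1.5 | 69.1 |

(each reading ± 1 percentage point)

- percentages count the substrate that a species holds: one side product A counts as two
- the earlier runs were read with a standard deviation of 1 percentage point
- steps thought possible: substrate -> intermediate; substrate + target -> side product A; intermediate -> side product B; intermediate <-> target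

1. the best flask by amount of intermediate, in percent of the substrate charged; "all alike" if 1.5 percentage points covers them all (winter / midnight / noon / all alike)
2. amount of intermediate at the end, in percent of the substrate charged, winter
3. amount of intermediate at the end, in percent of the substrate charged, midnight
4. amount of intermediate at the end, in percent of the substrate charged, noon

The balance of the substrate, the limiting reagent, gives both flows from the last readings. Taken as first order, the loss gives a feed constant k of 0.0251 h⁻¹ in Thursday's run and 0.246 h⁻¹ in Monday's run. Whatever has left the substrate but reads as neither intermediate nor target has drained away. Divided by the time and by the average intermediate, taken as half its last reading, this gives a drain constant d of 0.347 h⁻¹ on Thursday and 0.933 h⁻¹ on Monday. Temperature and concentration moved together in those runs, so this reckoning assumes first order and ln k and ln d straight in temperature. That gives noon k = 0.0736 h⁻¹ and d = 0.552 h⁻¹.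

Early in noon, well inside the drain time 1/d of 1.81 h, intermediate climbs by the fraction k of the substrate each hour. Later the drain is reckoned to catch up with the feed. The substrate's own time 1/k is longer, 13.6 h, so intermediate is then reckoned to follow the substrate in a quasi-steady state at q = k/(d − k), here 0.154, the hold-up ratio of intermediate to substrate. At the reading, noon is reckoned to keep substrate 55.5% and, with the start term e^(−dt) subtracted, intermediate 8.35%.

Stretched beyond the runs' temperatures, the same lines give winter k = 0.00981 h⁻¹, d = 0.231 h⁻¹, and intermediate 3.40%. For midnight they give k = 0.552 h⁻¹, d = 1.32 h⁻¹, and intermediate 0.865%. Noon is therefore reckoned best.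

The forecast gives 3.6% for winter, 1.3% for midnight and 9.4% for noon, in its words “Noon should hold the most.”

The flasks give 4.21% in winter, 1.02% at midnight and 13.0% at noon, so noon holds the most.

    substrate → intermediate (k = 0.00110 min⁻¹, Ea = 104 kJ mol⁻¹)
    substrate + target → side product A (k = 0.0170 L mol⁻¹ min⁻¹, Ea = 73.0 kJ mol⁻¹)
    intermediate → side product B (k = 0.00490 min⁻¹, Ea = 83.0 kJ mol⁻¹)
    intermediate ⇌ target (K = 1.80, k = 6.10 × 10⁻⁴ min⁻¹, Ea = 89.0 kJ mol⁻¹, ΔH = −17.0 kJ mol⁻¹)
    (constants at 20 °C)

Noon keeps substrate 58.6%, and its intermediate over substrate stands at 0.222, above q. The neighbouring flask is noon left until 15 h, with its amounts and temperature held. There the reckoning gives substrate 33.2% and intermediate 5.11%. The neighbouring flask holds substrate 36.3%, with a ratio of intermediate to substrate of 0.253 and intermediate 9.17%.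

(All runs are simulated for substances that don't exist.)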